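## Retrosynthetic overview

1. Target 17 is cut at the C5–C1' bond: the aryllithium from bromide 11 adds to (R)-2-silyloxypropanal 14 (Felkin–Anh, sets C1' as S; C2' R comes from methyl (R)-lactate), then desilylation.
2. Bromide 11 comes from trans ester 8: the C3 methyl is the reduced ester (iBu2AlH, MsCl, LiEt3BH), and the C5 bromine is kept as the handle for line 1.
3. Ester 8 comes from diazo ester 6. The feature used is that C2 of the dihydrofuran ring (ring B: O1–C2–C3–C3a–C7a) is a benzylic ether carbon carrying the dimethoxyphenyl ring (ring C). In the O-(3,4-dimethoxybenzyl) ether of ring A its C–H bonds therefore lie 1,5 to a carbene at C3, and a dirhodium carbenoid C–H insertion forms C2–C3.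
4. Diazo ester 6 comes from aryl iodide 4 and ethyl diazoacetate (Pd coupling); 4 comes from 4-bromo-2-methoxyphenol by ortho-iodination and O-alkylation with 3,4-dimethoxybenzyl chloride.
5. Ring order: rings A and C are bought; ring B is the only ring formed (step 4).

Key step: step 4

Assumption: with the parent 2-benzyloxyphenyl diazoacetates the (S)-tert-leucinate catalyst is taken to give the 2R series, so the mirror-image catalyst Rh2(R-PTTL)4 (dirhodium tetrakis[N-phthaloyl-(R)-tert-leucinate]) is specified for 2S; the configuration of 8 would be confirmed (the bromine allows anomalous-dispersion X-ray analysis) and the catalyst enantiomer exchanged if the sense proves opposite.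

## Route

Step 1
Reactants: 1 4-bromo-2-methoxyphenol
Product: 2 4-bromo-2-iodo-6-methoxyphenol
Conditions: NaI, NaOH, aq. NaOCl (slow addition), MeOH, 0 °C
Reagents that add atoms: sodium iodide, [Na+].[I-]
Why: Electrophilic aromatic iodination of the phenoxide by hypoiodite made in situ; the para position is blocked by bromine and one ortho position by OMe, so iodine should enter the only free position ortho to the phenoxide oxygen.

Step 2
Reactants: 2 4-bromo-2-iodo-6-methoxyphenol; 3 3,4-dimethoxybenzyl chloride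
Product: 4 5-bromo-2-[(3,4-dimethoxyphenyl)methoxy]-1-iodo-3-methoxybenzene
Conditions: K2CO3, Bu4NI (cat.), DMF, 50 °C
Reagents that add atoms: none
Why: Williamson ether synthesis (SN2 of the phenoxide on a reactive benzylic chloride), routine even for a phenol flanked by two ortho substituents.

Step 3
Reactants: 4 5-bromo-2-[(3,4-dimethoxyphenyl)methoxy]-1-iodo-3-methoxybenzene; 5 ethyl diazoacetate
Product: 6 ethyl 2-[5-bromo-2-[(3,4-dimethoxyphenyl)methoxy]-3-methoxyphenyl]-2-diazoacetate
Conditions: Pd(PPh3)4 (5 mol %), Et3N, Bu4NBr, MeCN, rt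
Reagents that add atoms: none
Why: Palladium-catalysed cross-coupling of an aryl iodide with ethyl diazoacetate with retention of the diazo group; zerovalent palladium inserts into C–I far faster than into C–Br at room temperature, so the bromide should survive.

Step 4
Reactants: 6 ethyl 2-[5-bromo-2-[(3,4-dimethoxyphenyl)methoxy]-3-methoxyphenyl]-2-diazoacetate
Product: 8 ethyl (2S,3S)-5-bromo-2-(3,4-dimethoxyphenyl)-7-methoxy-2,3-dihydro-1-benzofuran-3-carboxylate, via cis-(2S,3R) ester 7 (not isolated)
Conditions: Rh2(R-PTTL)4 (2 mol %), toluene, −78 °C; then NaOEt (0.3 equiv), EtOH, 0 °C to rt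
Reagents that add atoms: none
Why: Rh2(R-PTTL)4 decomposes the aryldiazoacetate with loss of N2 to an electrophilic donor/acceptor rhodium carbenoid, which inserts into one of the two enantiotopic O–CH2 hydrogens of the dimethoxybenzyl ether through a concerted, asynchronous three-centre transition state with retention at carbon; the closest known reaction type is the Rh2(PTTL)4-catalysed intramolecular C–H insertion of 2-benzyloxyphenyl diazoacetates to cis-2-aryl-2,3-dihydrobenzofuran-3-carboxylates. Ring B is closed by this 1,5 C–H insertion, which forms the C2–C3 bond through a five-membered transition state. C2 is set by the chiral carboxylate ligands, which distinguish the enantiotopic benzylic hydrogens (2S expected with the (R)-ligand, see the assumption), and the insertion is expected to give cis ester 7 kinetically. C3 is then set thermodynamically: catalytic NaOEt in EtOH (matched to the ester) epimerises the acidic C3–H so that the ester ends trans to the C2 aryl group, while C2 is untouched because ring opening would be the reverse of a disfavoured 5-endo closure. The step needs chemoselectivity for the benzylic ether C–H over cycloaddition to ring C, carbene dimerisation and oxonium ylide formation; the C–H bond is activated by both the ether oxygen and the electron-rich aryl ring, it is the only C–H within reach of a five-membered transition state, and the donor aryl group on the carbenoid and the low temperature temper its reactivity.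

Step 5
Reactants: 8 ethyl (2S,3S)-5-bromo-2-(3,4-dimethoxyphenyl)-7-methoxy-2,3-dihydro-1-benzofuran-3-carboxylate
Product: 9 [(2S,3R)-5-bromo-2-(3,4-dimethoxyphenyl)-7-methoxy-2,3-dihydro-1-benzofuran-3-yl]methanol
Conditions: iBu2AlH (2.5 equiv), CH2Cl2, −78 to 0 °C; aq. potassium sodium tartrate
Reagents that add atoms: none
Why: Hydride reduction of the ester to the primary alcohol, which leaves the aryl bromide and aryl ethers alone; the change of descriptor at C3 is only a CIP priority change.

Step 6
Reactants: 9 [(2S,3R)-5-bromo-2-(3,4-dimethoxyphenyl)-7-methoxy-2,3-dihydro-1-benzofuran-3-yl]methanol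
Product: 10 [(2S,3R)-5-bromo-2-(3,4-dimethoxyphenyl)-7-methoxy-2,3-dihydro-1-benzofuran-3-yl]methyl methanesulfonate
Conditions: MsCl, Et3N, CH2Cl2, 0 °C
Reagents that add atoms: methanesulfonyl chloride, CS(=O)(=O)Cl
Why: Sulfonylation of an unhindered primary alcohol, with no stereocentre involved.

Step 7
Reactants: 10 [(2S,3R)-5-bromo-2-(3,4-dimethoxyphenyl)-7-methoxy-2,3-dihydro-1-benzofuran-3-yl]methyl methanesulfonate
Product: 11 (2S,3S)-5-bromo-2-(3,4-dimethoxyphenyl)-7-methoxy-3-methyl-2,3-dihydro-1-benzofuran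
Conditions: LiEt3BH, THF, 0 °C to rt
Reagents that add atoms: none
Why: SN2 displacement of a primary mesylate by hydride (reductive deoxygenation), which outruns E2 elimination and does not reduce the aryl bromide at this temperature.

Step 8
Reactants: 12 methyl (R)-lactate
Product: 13 methyl (2R)-2-[(tert-butyldiphenylsilyl)oxy]propanoate
Conditions: TBDPSCl, imidazole, DMF, rt
Reagents that add atoms: tert-butyl(chloro)diphenylsilane, CC(C)(C)[Si](Cl)(c1ccccc1)c1ccccc1
Why: Imidazole-promoted silylation of the secondary alcohol, which does not touch the stereocentre.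

Step 9
Reactants: 13 methyl (2R)-2-[(tert-butyldiphenylsilyl)oxy]propanoate
Product: 14 (2R)-2-[(tert-butyldiphenylsilyl)oxy]propanal
Conditions: iBu2AlH (1.05 equiv), Et2O, −78 °C; MeOH quench at −78 °C, aq. potassium sodium tartrate
Reagents that add atoms: none
Why: Partial reduction of the ester to the aldehyde through the tetrahedral aluminium hemiacetal, which is stable at −78 °C; the aldehyde is used at once to avoid racemisation.

Step 10
Reactants: 11 (2S,3S)-5-bromo-2-(3,4-dimethoxyphenyl)-7-methoxy-3-methyl-2,3-dihydro-1-benzofuran; 14 (2R)-2-[(tert-butyldiphenylsilyl)oxy]propanal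
Product: 16 (1S,2R)-2-[(tert-butyldiphenylsilyl)oxy]-1-[(2S,3S)-2-(3,4-dimethoxyphenyl)-7-methoxy-3-methyl-2,3-dihydro-1-benzofuran-5-yl]propan-1-ol, via aryllithium 15 (not isolated)
Conditions: n-BuLi, THF, −78 °C; then 14, −78 °C; then H2O
Reagents that add atoms: none
Why: Bromine–lithium exchange followed by 1,2-addition to the aldehyde under Felkin–Anh (non-chelation) control, the bulky non-chelating silyloxy group lying anti to the incoming aryl group, which should set C1' as S (anti to C2'); the minor syn isomer is to be removed by chromatography.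

Step 11
Reactants: 16 (1S,2R)-2-[(tert-butyldiphenylsilyl)oxy]-1-[(2S,3S)-2-(3,4-dimethoxyphenyl)-7-methoxy-3-methyl-2,3-dihydro-1-benzofuran-5-yl]propan-1-ol
Product: 17 (1S,2R)-1-[(2S,3S)-2-(3,4-dimethoxyphenyl)-7-methoxy-3-methyl-2,3-dihydro-1-benzofuran-5-yl]propane-1,2-diol
Conditions: Bu4NF, THF, 0 °C to rt
Reagents that add atoms: none
Why: Fluoride-mediated desilylation under non-acidic conditions, chosen because the electron-rich benzylic alcohol and the benzylic ether at C2 would ionise in acid; any silyl migration between the two hydroxyls ends in the same diol.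

## Compound list

1 | 4-bromo-2-methoxyphenol | COc1cc(Br)ccc1O | starting material
2 | 4-bromo-2-iodo-6-methoxyphenol | COc1cc(Br)cc(I)c1O | intermediate
3 | 3,4-dimethoxybenzyl chloride | COc1ccc(CCl)cc1OC | starting material
4 | 5-bromo-2-[(3,4-dimethoxyphenyl)methoxy]-1-iodo-3-methoxybenzene | COc1ccc(COc2c(I)cc(Br)cc2OC)cc1OC | intermediate
5 | ethyl diazoacetate | CCOC(=O)C=[N+]=[N-] | starting material
6 | ethyl 2-[5-bromo-2-[(3,4-dimethoxyphenyl)methoxy]-3-methoxyphenyl]-2-diazoacetate | CCOC(=O)C(=[N+]=[N-])c1cc(Br)cc(OC)c1OCc1ccc(OC)c(OC)c1 | intermediate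
7 | ethyl (2S,3R)-5-bromo-2-(3,4-dimethoxyphenyl)-7-methoxy-2,3-dihydro-1-benzofuran-3-carboxylate (cis) | COc1ccc([C@H]2Oc3c(OC)cc(Br)cc3[C@H]2C(=O)OCC)cc1OC | intermediate
8 | ethyl (2S,3S)-5-bromo-2-(3,4-dimethoxyphenyl)-7-methoxy-2,3-dihydro-1-benzofuran-3-carboxylate (trans) | COc1ccc([C@H]2Oc3c(OC)cc(Br)cc3[C@@H]2C(=O)OCC)cc1OC | intermediate
9 | [(2S,3R)-5-bromo-2-(3,4-dimethoxyphenyl)-7-methoxy-2,3-dihydro-1-benzofuran-3-yl]methanol | COc1ccc([C@H]2Oc3c(OC)cc(Br)cc3[C@@H]2CO)cc1OC | intermediate
10 | [(2S,3R)-5-bromo-2-(3,4-dimethoxyphenyl)-7-methoxy-2,3-dihydro-1-benzofuran-3-yl]methyl methanesulfonate | COc1ccc([C@H]2Oc3c(OC)cc(Br)cc3[C@@H]2COS(C)(=O)=O)cc1OC | intermediate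
11 | (2S,3S)-5-bromo-2-(3,4-dimethoxyphenyl)-7-methoxy-3-methyl-2,3-dihydro-1-benzofuran | COc1ccc([C@H]2Oc3c(OC)cc(Br)cc3[C@@H]2C)cc1OC | intermediate
12 | methyl (R)-lactate | C[C@@H](O)C(=O)OC | starting material
13 | methyl (2R)-2-[(tert-butyldiphenylsilyl)oxy]propanoate | C[C@@H](O[Si](c1ccccc1)(c1ccccc1)C(C)(C)C)C(=O)OC | intermediate
14 | (2R)-2-[(tert-butyldiphenylsilyl)oxy]propanal | C[C@@H](O[Si](c1ccccc1)(c1ccccc1)C(C)(C)C)C=O | intermediate
15 | [(2S,3S)-2-(3,4-dimethoxyphenyl)-7-methoxy-3-methyl-2,3-dihydro-1-benzofuran-5-yl]lithium | COc1ccc([C@H]2Oc3c(OC)cc([Li])cc3[C@@H]2C)cc1OC | intermediate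
16 | (1S,2R)-2-[(tert-butyldiphenylsilyl)oxy]-1-[(2S,3S)-2-(3,4-dimethoxyphenyl)-7-methoxy-3-methyl-2,3-dihydro-1-benzofuran-5-yl]propan-1-ol | COc1ccc([C@H]2Oc3c(OC)cc([C@H](O)[C@@H](C)O[Si](c4ccccc4)(c4ccccc4)C(C)(C)C)cc3[C@@H]2C)cc1OC | intermediate
17 | (1S,2R)-1-[(2S,3S)-2-(3,4-dimethoxyphenyl)-7-methoxy-3-methyl-2,3-dihydro-1-benzofuran-5-yl]propane-1,2-diol | COc1ccc([C@H]2Oc3c(OC)cc([C@H](O)[C@@H](C)O)cc3[C@@H]2C)cc1OC | target

## Step count and risks

Total step count: 11 (steps 1–7, 10 and 11 in the main line; steps 8 and 9 for the aldehyde).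
Longest linear sequence: 9 steps (1–7, 10, 11).

**Step 4 (key step).** The catalyst may discriminate poorly between the two enantiotopic benzylic hydrogens on this 3-methoxy-5-bromo-substituted ring A, so that 8 is formed with too low an enantiomeric purity. The fallback sets out from 8 of any enantiomeric purity (an achiral catalyst such as Rh2(OAc)4 could then serve for the insertion) and comes back at 9. It replaces catalyst control by separation of covalent diastereomers. Saponification (LiOH, THF/H2O) would give (2S,3S)-5-bromo-2-(3,4-dimethoxyphenyl)-7-methoxy-2,3-dihydro-1-benzofuran-3-carboxylic acid F1. Pivaloyl chloride and Et3N would convert it into the mixed pivalic anhydride F2, which in the same flask acylates (4S)-4-benzyl-1,3-oxazolidin-2-one (LiCl, Et3N, THF) to the N-acyl oxazolidinone F3. F3 would be freed from its (2R,3R)-acyl diastereomer by chromatography or crystallisation. Reductive cleavage with LiBH4 (THF/H2O, 0 °C) would then give alcohol 9 and return the auxiliary.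

**Step 3.** The diazo ester or ethyl diazoacetate may decompose on palladium (carbene dimerisation), or the coupling may stall on this ortho-alkoxy, electron-rich iodide. The fallback sets out from 4 and comes back at 6, building the diazo group by a Bamford–Stevens sequence. Iodine–magnesium exchange (iPrMgCl·LiCl, THF, −40 °C; the C–Br bond is inert at this temperature) would give the arylmagnesium chloride F4. Addition of F4 to excess diethyl oxalate at −78 °C would give ethyl 2-[5-bromo-2-[(3,4-dimethoxyphenyl)methoxy]-3-methoxyphenyl]-2-oxoacetate F5. Condensation with TsNHNH2 (EtOH, 60 °C) would give the tosylhydrazone F6, and DBU in CH2Cl2 at rt would eliminate sulfinate to give 6.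

**Step 10.** The facial selectivity of the aryllithium addition may be poor (Felkin against anti-Felkin attack), and some aldehyde may be lost through enolisation, so that the C1' epimers form in comparable amounts. The fallback sets out from 11 (through 15) and from 13 and comes back at 17; it moves the stereo-determining event to a chelation-controlled ketone reduction. Ester 13 would be converted into the Weinreb amide (2R)-2-[(tert-butyldiphenylsilyl)oxy]-N-methoxy-N-methylpropanamide F7 (MeNHOMe·HCl, iPrMgCl, THF, −20 °C). Aryllithium 15 would add once to F7 to give the silyloxy ketone F8. Buffered desilylation (Bu4NF, AcOH, THF, 0 °C) would give the alpha-hydroxy ketone F9. Zn(BH4)2 in Et2O at −20 °C would reduce F9 through the five-membered zinc chelate, with hydride delivered anti to the C2' methyl, which should give the anti (1S,2R) diol 17 directly.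

## Further compounds

F1 | step 4 | (2S,3S)-5-bromo-2-(3,4-dimethoxyphenyl)-7-methoxy-2,3-dihydro-1-benzofuran-3-carboxylic acid | COc1ccc([C@H]2Oc3c(OC)cc(Br)cc3[C@@H]2C(=O)O)cc1OC
F2 | step 4 | (2S,3S)-5-bromo-2-(3,4-dimethoxyphenyl)-7-methoxy-2,3-dihydro-1-benzofuran-3-carboxylic 2,2-dimethylpropanoic anhydride | COc1ccc([C@H]2Oc3c(OC)cc(Br)cc3[C@@H]2C(=O)OC(=O)C(C)(C)C)cc1OC
F3 | step 4 | (4S)-4-benzyl-3-[(2S,3S)-5-bromo-2-(3,4-dimethoxyphenyl)-7-methoxy-2,3-dihydro-1-benzofuran-3-carbonyl]-1,3-oxazolidin-2-one | COc1ccc([C@H]2Oc3c(OC)cc(Br)cc3[C@@H]2C(=O)N4C(=O)OC[C@@H]4Cc5ccccc5)cc1OC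
F4 | step 3 | [5-bromo-2-[(3,4-dimethoxyphenyl)methoxy]-3-methoxyphenyl]magnesium chloride | Cl[Mg]c1cc(Br)cc(OC)c1OCc1ccc(OC)c(OC)c1
F5 | step 3 | ethyl 2-[5-bromo-2-[(3,4-dimethoxyphenyl)methoxy]-3-methoxyphenyl]-2-oxoacetate | CCOC(=O)C(=O)c1cc(Br)cc(OC)c1OCc1ccc(OC)c(OC)c1
F6 | step 3 | ethyl 2-[5-bromo-2-[(3,4-dimethoxyphenyl)methoxy]-3-methoxyphenyl]-2-[2-(4-methylbenzenesulfonyl)hydrazinylidene]acetate | CCOC(=O)C(=NNS(=O)(=O)c1ccc(C)cc1)c1cc(Br)cc(OC)c1OCc1ccc(OC)c(OC)c1
F7 | step 10 | (2R)-2-[(tert-butyldiphenylsilyl)oxy]-N-methoxy-N-methylpropanamide | C[C@@H](O[Si](c1ccccc1)(c1ccccc1)C(C)(C)C)C(=O)N(C)OC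
F8 | step 10 | (2R)-2-[(tert-butyldiphenylsilyl)oxy]-1-[(2S,3S)-2-(3,4-dimethoxyphenyl)-7-methoxy-3-methyl-2,3-dihydro-1-benzofuran-5-yl]propan-1-one | COc1ccc([C@H]2Oc3c(OC)cc(C(=O)[C@@H](C)O[Si](c4ccccc4)(c4ccccc4)C(C)(C)C)cc3[C@@H]2C)cc1OC
F9 | step 10 | (2R)-1-[(2S,3S)-2-(3,4-dimethoxyphenyl)-7-methoxy-3-methyl-2,3-dihydro-1-benzofuran-5-yl]-2-hydroxypropan-1-one | COc1ccc([C@H]2Oc3c(OC)cc(C(=O)[C@@H](C)O)cc3[C@@H]2C)cc1OC
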